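**Retrosynthetic overview**

1. The target is reached by acetal cleavage of its 5,7-bis(methoxymethyl) ether, the last step.
2. Ring C (O1–C2–C3–C4–C4a–C8a) is disconnected at O1–C8a and C4–C4a. It comes from a four-membered (S)-4-aryloxetan-2-one (O1, C2, C3, C4 and the stereocentre) that is expanded by the two carbons of 3,5-bis(methoxymethoxy)benzyne (C8a, C4a, with the rest of ring A).
3. Enabling feature: O1, C2, C3 and C4 of ring C form a 3-oxypropanoyl unit that can be stored as a strained oxetan-2-one whose O1–C4 acyl–oxygen bond is weak and electrophilic. In ring A the neighbours C4a and C8a are flanked by the C5 oxygen and by C8–H, the footprint of a 3-alkoxybenzyne polarised to take O1 at C8a and C4 at C4a.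
4. The β-lactone comes from the β-hydroxy acid and this from the β-keto ester (asymmetric transfer hydrogenation sets C2). The keto ester comes from 6-acetyl-2,2-dimethyl-8-prenylchromene, made from 3'-bromo-4'-hydroxyacetophenone by propargyl ether rearrangement and Stille prenylation. The aryne precursor comes from 5-bromoresorcinol.
5. Ring order: rings A and B are bought as benzenes; ring D (dimethylpyran) is formed first, then the temporary oxetanone, and ring C last by ring expansion.

Key step: step 12

Remark: the configuration written at C2 in the target SMILES is (S). Flavanone numbering (O1, C2, C3, C4, C4a, C5–C8, C8a) is used for rings C and A, and "chromenyl" below means the 2,2-dimethyl-8-(3-methylbut-2-en-1-yl)-2H-chromen-6-yl group (ring B with fused ring D and the prenyl group).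

**Route**

Step 1
Reactants: 1 bromohydroxyacetophenone 1-(3-bromo-4-hydroxyphenyl)ethan-1-one; 2 3-chloro-3-methylbut-1-yne
Product: 3 propargyl ether 1-{3-bromo-4-[(2-methylbut-3-yn-2-yl)oxy]phenyl}ethan-1-one
Conditions: CuCl2·2H2O (cat.), DBU, MeCN, 0 °C → rt
Reagents that add atoms: none
Why: Copper-catalysed O-propargylation; the copper acetylide of 2 ionises to a propargyl cation equivalent that the acidic, acyl-activated phenoxide captures at the tertiary carbon, a reaction type that suits electron-poor phenols.

Step 2
Reactants: 3 propargyl ether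
Product: 6 bromochromene ketone 1-(8-bromo-2,2-dimethyl-2H-chromen-6-yl)ethan-1-one, via o-allenylphenol 4 (not isolated), via o-quinone methide 5 (not isolated)
Conditions: N,N-diethylaniline, 190 °C
Reagents that add atoms: none
Why: Aromatic propargyl Claisen rearrangement to the only free ortho position (the other is blocked by bromine), then 1,5-hydrogen shift and oxa-6π electrocyclisation, should close the 2,2-dimethylpyran ring D.

Step 3
Reactants: 6 bromochromene ketone; 7 tributyl(3-methylbut-2-en-1-yl)stannane
Product: 8 prenylchromene ketone 1-[2,2-dimethyl-8-(3-methylbut-2-en-1-yl)-2H-chromen-6-yl]ethan-1-one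
Conditions: Pd(PPh3)4 (5 mol%), DMF, 95 °C
Reagents that add atoms: none
Why: Stille cross-coupling; oxidative addition of zerovalent palladium into the C–Br bond, transmetalation with the allylic stannane and reductive elimination at the primary allyl terminus should give the linear prenyl arene.

Step 4
Reactants: 8 prenylchromene ketone; 9 diethyl carbonate
Product: 10 β-keto ester ethyl 3-chromenyl-3-oxopropanoate
Conditions: NaH, THF, reflux; then aq. HCl, 0 °C
Reagents that add atoms: none
Why: Crossed Claisen condensation of the methyl ketone enolate with the non-enolisable carbonate, driven forward by deprotonation of the β-keto ester formed.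

Step 5
Reactants: 10 β-keto ester
Product: 11 hydroxy ester ethyl (3S)-3-chromenyl-3-hydroxypropanoate
Conditions: RuCl[(S,S)-TsDPEN](p-cymene) (1 mol%), HCO2H/Et3N (5:2), DMF, 35 °C
Reagents that add atoms: none
Why: Noyori–Ikariya asymmetric transfer hydrogenation of the aryl ketone through the six-membered outer-sphere transition state in which the aryl group lies under the η6-arene, so the (S,S) ligand should deliver hydride to the Re face and set the (S) carbinol centre (the later C2), while the chromene and prenyl double bonds are not reduced.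

Step 6
Reactants: 11 hydroxy ester
Product: 12 hydroxy acid (3S)-3-chromenyl-3-hydroxypropanoic acid
Conditions: LiOH·H2O, THF/H2O, 0 °C; then 1 M HCl to pH 4, 0 °C
Reagents that add atoms: lithium hydroxide, [Li+].[OH-]
Why: Ester saponification by acyl substitution under cold conditions that leave the benzylic carbinol centre untouched, with acidification only to pH 4 to avoid ionisation of the electron-rich benzylic alcohol.

Step 7
Reactants: 12 hydroxy acid
Product: 14 β-lactone (4S)-4-chromenyloxetan-2-one, via mixed anhydride 13 (not isolated)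
Conditions: PhSO2Cl, pyridine, 0–4 °C
Reagents that add atoms: none
Why: β-Lactonisation by carboxyl activation; the hydroxyl oxygen attacks the carboxylic–sulfonic mixed anhydride in a 4-exo-trig acyl substitution, so the C–O bond at the stereocentre is not broken and the (S) configuration is retained.

Step 8
Reactants: 15 5-bromobenzene-1,3-diol
Product: 16 bromo bis-acetal 1-bromo-3,5-bis(methoxymethoxy)benzene
Conditions: MOMCl, i-Pr2NEt, CH2Cl2, 0 °C → rt
Reagents that add atoms: chloromethyl methyl ether, COCCl
Why: Williamson-type O-alkylation of both phenols by the reactive α-chloro ether under amine base.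

Step 9
Reactants: 16 bromo bis-acetal
Product: 17 phenol 3,5-bis(methoxymethoxy)phenol
Conditions: Pd2(dba)3 (cat.), t-BuXPhos, KOH, 1,4-dioxane/H2O, 100 °C; then aq. NH4Cl
Reagents that add atoms: potassium hydroxide, [K+].[OH-]
Why: Palladium-catalysed C–O cross-coupling of the aryl bromide with hydroxide, the bulky biarylphosphine enabling C–O reductive elimination; the acetal ethers are stable to hot aqueous base.

Step 10
Reactants: 17 phenol
Product: 18 bromophenol 2-bromo-3,5-bis(methoxymethoxy)phenol
Conditions: NBS (1.0 equiv), i-Pr2NH (10 mol%), CH2Cl2, −78 → 0 °C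
Reagents that add atoms: N-bromosuccinimide, O=C1CCC(=O)N1Br
Why: Amine-mediated ortho-selective electrophilic bromination; the N-bromoamine, hydrogen-bonded to the phenol, should deliver bromine to one of the two equivalent ortho positions in preference to the more hindered position between the two acetal ethers.

Step 11
Reactants: 18 bromophenol
Product: 22 silylaryl triflate 3,5-bis(methoxymethoxy)-2-(trimethylsilyl)phenyl trifluoromethanesulfonate, via aryl silyl ether 19 (not isolated), via aryllithium 20 (not isolated), via lithium phenoxide 21 (not isolated)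
Conditions: HMDS, THF, 65 °C, then evaporation; n-BuLi, THF, −78 °C; PhNTf2, −78 °C → rt
Reagents that add atoms: hexamethyldisilazane, C[Si](C)(C)N[Si](C)(C)C; N-phenylbis(trifluoromethanesulfonimide), O=S(=O)(N(c1ccccc1)S(=O)(=O)C(F)(F)F)C(F)(F)F
Why: O-silylation, bromine–lithium exchange and retro-Brook 1,3 O→C silyl shift (driven by formation of the lithium phenoxide) place the silyl group ortho to oxygen, and the phenoxide is then O-sulfonylated by the mild triflyl donor.

Step 12
Reactants: 14 β-lactone; 22 silylaryl triflate
Product: 24 protected flavanone (2S)-2-chromenyl-5,7-bis(methoxymethoxy)-2,3-dihydro-4H-chromen-4-one, via aryne 23 (not isolated)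
Conditions: CsF (3 equiv), MeCN/toluene (1:1), 22 added slowly, 0 °C → rt
Reagents that add atoms: none
Why: Proposed new method: fluoride-induced 1,2-elimination of 22 releases aryne 23; the ring oxygen O1 of oxetanone 14 adds to the aryne carbon that becomes C8a, the aryl anion formed at the future C4a attacks the lactone carbonyl C4 through a four-membered tetrahedral intermediate, and collapse of this intermediate with cleavage of the strained O1–C4 bond amounts to insertion of the aryne into the acyl–oxygen σ bond. The closest known reactions are aryne insertion into the N–C(O) bond of amides and ureas and into the O–C(O) bond of carboxylic acids, and the two-carbon ring expansion of cyclic β-keto esters by aryne acyl-alkylation; an oxetan-2-one should qualify because ring strain weakens its ester resonance, leaving the ring oxygen ether-like and the acyl carbon unusually electrophilic, and because the acyl shift releases that strain. Ring C is therefore not closed from a chain but grows from the four-membered ring by two atoms: bond O1–C8a forms by intermolecular nucleophilic addition and bond C4–C4a by 4-exo-trig attack followed by fragmentation. No new stereocentre is created: C2 is the former C4 of the lactone, none of its four bonds is touched, and its (S) configuration should be carried over unchanged. The step needs regioselectivity, which the methoxymethoxy group beside the triple bond secures by stabilising the aryl anion ortho to it and making the distal carbon the electrophilic one (the second, remote methoxymethoxy group cannot override this), and chemoselectivity for the lactone oxygen over the ene reaction of the prenyl group, which slow release of the aryne into a concentrated solution of 14 should favour. Should fluoride open the acyl–oxygen bond reversibly, the resulting alkoxide would be arylated and acylated in the same sense and give the same product.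

Step 13
Reactants: 24 protected flavanone
Product: 25 target (2S)-2-chromenyl-5,7-dihydroxy-2,3-dihydro-4H-chromen-4-one
Conditions: HCl (1.25 M in MeOH), THF, 0 °C → rt
Reagents that add atoms: none
Why: Acid-catalysed acetal exchange (methanolysis) of the two methoxymethyl ethers under cold anhydrous conditions that should leave the chromene and prenyl double bonds and the benzylic C2–O1 bond intact, so C2 should stay (S).

**Compound list**

1 | 1-(3-bromo-4-hydroxyphenyl)ethan-1-one | CC(=O)c1ccc(O)c(Br)c1 | starting material
2 | 3-chloro-3-methylbut-1-yne | C#CC(C)(C)Cl | starting material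
3 | 1-{3-bromo-4-[(2-methylbut-3-yn-2-yl)oxy]phenyl}ethan-1-one | CC(=O)c1ccc(OC(C)(C)C#C)c(Br)c1 | intermediate
4 | 1-[3-bromo-4-hydroxy-5-(3-methylbuta-1,2-dien-1-yl)phenyl]ethan-1-one | CC(=O)c1cc(Br)c(O)c(C=C=C(C)C)c1 | intermediate (not isolated)
5 | 4-acetyl-2-bromo-6-(3-methylbut-2-en-1-ylidene)cyclohexa-2,4-dien-1-one | CC(=O)C1=CC(=CC=C(C)C)C(=O)C(Br)=C1 | intermediate (not isolated)
6 | 1-(8-bromo-2,2-dimethyl-2H-chromen-6-yl)ethan-1-one | CC(=O)c1cc(Br)c2OC(C)(C)C=Cc2c1 | intermediate
7 | tributyl(3-methylbut-2-en-1-yl)stannane | CCCC[Sn](CCCC)(CCCC)CC=C(C)C | starting material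
8 | 1-[2,2-dimethyl-8-(3-methylbut-2-en-1-yl)-2H-chromen-6-yl]ethan-1-one | CC(=O)c1cc(CC=C(C)C)c2OC(C)(C)C=Cc2c1 | intermediate
9 | diethyl carbonate | CCOC(=O)OCC | starting material
10 | ethyl 3-[2,2-dimethyl-8-(3-methylbut-2-en-1-yl)-2H-chromen-6-yl]-3-oxopropanoate | CCOC(=O)CC(=O)c1cc(CC=C(C)C)c2OC(C)(C)C=Cc2c1 | intermediate
11 | ethyl (3S)-3-[2,2-dimethyl-8-(3-methylbut-2-en-1-yl)-2H-chromen-6-yl]-3-hydroxypropanoate | CCOC(=O)C[C@H](O)c1cc(CC=C(C)C)c2OC(C)(C)C=Cc2c1 | intermediate
12 | (3S)-3-[2,2-dimethyl-8-(3-methylbut-2-en-1-yl)-2H-chromen-6-yl]-3-hydroxypropanoic acid | OC(=O)C[C@H](O)c1cc(CC=C(C)C)c2OC(C)(C)C=Cc2c1 | intermediate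
13 | benzenesulfonic (3S)-3-[2,2-dimethyl-8-(3-methylbut-2-en-1-yl)-2H-chromen-6-yl]-3-hydroxypropanoic anhydride | O=C(C[C@H](O)c1cc(CC=C(C)C)c2OC(C)(C)C=Cc2c1)OS(=O)(=O)c1ccccc1 | intermediate (not isolated)
14 | (4S)-4-[2,2-dimethyl-8-(3-methylbut-2-en-1-yl)-2H-chromen-6-yl]oxetan-2-one | O=C1C[C@H](O1)c1cc(CC=C(C)C)c2OC(C)(C)C=Cc2c1 | intermediate
15 | 5-bromobenzene-1,3-diol | Oc1cc(O)cc(Br)c1 | starting material
16 | 1-bromo-3,5-bis(methoxymethoxy)benzene | COCOc1cc(Br)cc(OCOC)c1 | intermediate
17 | 3,5-bis(methoxymethoxy)phenol | COCOc1cc(O)cc(OCOC)c1 | intermediate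
18 | 2-bromo-3,5-bis(methoxymethoxy)phenol | COCOc1cc(OCOC)c(Br)c(O)c1 | intermediate
19 | [2-bromo-3,5-bis(methoxymethoxy)phenoxy]trimethylsilane | COCOc1cc(OCOC)c(Br)c(O[Si](C)(C)C)c1 | intermediate (not isolated)
20 | {2,4-bis(methoxymethoxy)-6-[(trimethylsilyl)oxy]phenyl}lithium | [Li]c1c(O[Si](C)(C)C)cc(OCOC)cc1OCOC | intermediate (not isolated)
21 | lithium 3,5-bis(methoxymethoxy)-2-(trimethylsilyl)phenolate | [Li+].COCOc1cc(OCOC)c([Si](C)(C)C)c([O-])c1 | intermediate (not isolated)
22 | 3,5-bis(methoxymethoxy)-2-(trimethylsilyl)phenyl trifluoromethanesulfonate | COCOc1cc(OCOC)c([Si](C)(C)C)c(OS(=O)(=O)C(F)(F)F)c1 | intermediate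
23 | 3,5-bis(methoxymethoxy)benzyne (1,2-didehydro-3,5-bis(methoxymethoxy)benzene) | COCOC1=CC(OCOC)=CC#C1 | intermediate (not isolated)
24 | (2S)-2-[2,2-dimethyl-8-(3-methylbut-2-en-1-yl)-2H-chromen-6-yl]-5,7-bis(methoxymethoxy)-2,3-dihydro-4H-chromen-4-one | CC(C)=CCc1cc([C@@H]2CC(=O)c3c(OCOC)cc(OCOC)cc3O2)cc2c1OC(C)(C)C=C2 | intermediate
25 | (2S)-2-[2,2-dimethyl-8-(3-methylbut-2-en-1-yl)-2H-chromen-6-yl]-5,7-dihydroxy-2,3-dihydro-4H-chromen-4-one | CC(C)=CCc1cc([C@@H]2CC(=O)c3c(O)cc(O)cc3O2)cc2c1OC(C)(C)C=C2 | target

**Step count and risks**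

Total step count: 13. Longest linear sequence: 9 steps (steps 1–7, 12 and 13).

Steps most likely to fail:

Step 12 (proposed new method). The aryne may be consumed by fluoride or by the ene reaction with the prenyl group before the weakly nucleophilic lactone oxygen captures it. Attack through the carbonyl oxygen followed by ionisation of the benzylic C–O bond, or fluoride-induced opening of ring C in the product to the chalcone, would erode the enantiopurity. The fallback is aryne-free and uses known chemistry; it sets out from 10 and 18 and comes back at 24. Keto ester 10 is reduced with the enantiomeric catalyst RuCl[(R,R)-TsDPEN](p-cymene) to ethyl (3R)-3-chromenyl-3-hydroxypropanoate F1. F1 is silylated (TBSCl, imidazole, DMF) to its tert-butyldimethylsilyl ether F2 and converted (MeNHOMe·HCl, i-PrMgCl, THF, −20 °C) into the N-methoxy-N-methylamide F3. Bromophenol 18 is deprotonated and bromine–lithium exchanged (n-BuLi, 2.2 equiv, THF, −78 °C) to lithium 2-lithio-3,5-bis(methoxymethoxy)phenolate F4, which is acylated by F3 to the 2-hydroxyaryl ketone F5. Buffered desilylation (TBAF, AcOH, THF) gives the hydroxy ketone F6. An intramolecular Mitsunobu etherification (PPh3, DIAD, THF, 0 °C) then closes ring C by attack of the phenol on the activated carbinol with inversion, which should turn the (R) alcohol into (S)-24.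

Step 7. The β-lactone carries an electron-rich para-alkoxyaryl group on its carbinol carbon, so ionisation of the benzylic C–O bond with loss of CO2 to the styrene may occur during formation or purification. The fallback avoids the lactone; it sets out from 11 and 22 and comes back at 24. Hydroxy ester 11 is deprotonated in situ (NaH, THF, 0 °C) and treated with 22 (in excess) and CsF. O-arylation of the alkoxide by aryne 23 at the same distal carbon, followed by acylation of the aryl anion by the tethered ethyl ester through a six-membered transition state, is the known aryne annulation of ester-bearing oxygen nucleophiles (as in xanthone formation from salicylates). It should give 24 with C2 untouched, the excess aryne scavenging the ethoxide that is released. This fallback makes no new compound (F0).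

Step 10. Bromination may go to the position between the two acetal ethers (para to the hydroxyl) or proceed twice, so that the wanted ortho isomer is formed unselectively. The fallback replaces electrophilic substitution by directed ortho-metalation; it sets out from 17 and comes back at 22. Phenol 17 is carbamoylated (ClCONEt2, K2CO3, MeCN) to 3,5-bis(methoxymethoxy)phenyl N,N-diethylcarbamate F7. s-BuLi/TMEDA (THF, −78 °C) should lithiate between the carbamate and one acetal ether to give the ortho-lithiated carbamate F8, which is silylated with TMSCl to the ortho-silyl carbamate F9. Reductive cleavage of the carbamate with Cp2Zr(H)Cl (THF, rt) gives 3,5-bis(methoxymethoxy)-2-(trimethylsilyl)phenol F10, and triflation (NaH, PhNTf2, THF) gives 22.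

**Further compounds**

F1 | step 12 | ethyl (3R)-3-[2,2-dimethyl-8-(3-methylbut-2-en-1-yl)-2H-chromen-6-yl]-3-hydroxypropanoate | CCOC(=O)C[C@@H](O)c1cc(CC=C(C)C)c2OC(C)(C)C=Cc2c1
F2 | step 12 | ethyl (3R)-3-[(tert-butyldimethylsilyl)oxy]-3-[2,2-dimethyl-8-(3-methylbut-2-en-1-yl)-2H-chromen-6-yl]propanoate | CCOC(=O)C[C@@H](O[Si](C)(C)C(C)(C)C)c1cc(CC=C(C)C)c2OC(C)(C)C=Cc2c1
F3 | step 12 | (3R)-3-[(tert-butyldimethylsilyl)oxy]-3-[2,2-dimethyl-8-(3-methylbut-2-en-1-yl)-2H-chromen-6-yl]-N-methoxy-N-methylpropanamide | CON(C)C(=O)C[C@@H](O[Si](C)(C)C(C)(C)C)c1cc(CC=C(C)C)c2OC(C)(C)C=Cc2c1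
F4 | step 12 | lithium 2-lithio-3,5-bis(methoxymethoxy)phenolate | [Li+].[Li]c1c([O-])cc(OCOC)cc1OCOC
F5 | step 12 | (3R)-3-[(tert-butyldimethylsilyl)oxy]-3-[2,2-dimethyl-8-(3-methylbut-2-en-1-yl)-2H-chromen-6-yl]-1-[2-hydroxy-4,6-bis(methoxymethoxy)phenyl]propan-1-one | COCOc1cc(O)c(C(=O)C[C@@H](O[Si](C)(C)C(C)(C)C)c2cc(CC=C(C)C)c3OC(C)(C)C=Cc3c2)c(OCOC)c1
F6 | step 12 | (3R)-3-[2,2-dimethyl-8-(3-methylbut-2-en-1-yl)-2H-chromen-6-yl]-3-hydroxy-1-[2-hydroxy-4,6-bis(methoxymethoxy)phenyl]propan-1-one | COCOc1cc(O)c(C(=O)C[C@@H](O)c2cc(CC=C(C)C)c3OC(C)(C)C=Cc3c2)c(OCOC)c1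
F0 | step 7 | none | none
F7 | step 10 | 3,5-bis(methoxymethoxy)phenyl N,N-diethylcarbamate | CCN(CC)C(=O)Oc1cc(OCOC)cc(OCOC)c1
F8 | step 10 | {2-[(diethylcarbamoyl)oxy]-4,6-bis(methoxymethoxy)phenyl}lithium | [Li]c1c(OC(=O)N(CC)CC)cc(OCOC)cc1OCOC
F9 | step 10 | 3,5-bis(methoxymethoxy)-2-(trimethylsilyl)phenyl N,N-diethylcarbamate | CCN(CC)C(=O)Oc1cc(OCOC)cc(OCOC)c1[Si](C)(C)C
F10 | step 10 | 3,5-bis(methoxymethoxy)-2-(trimethylsilyl)phenol | COCOc1cc(O)c([Si](C)(C)C)c(OCOC)c1
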